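Side product cannot be read off the noon run of this flask: its columns hold target and substrate and no third species.

all flasks: substrate 20 mM; partner 1.05 equiv

| flask | remark | time |
|---|---|---|
| noon | the very flask that is asked about, followed so far |  |
| flask |  | 30 h |

noon run (percent of the substrate charged)

| time / h | target / % | substrate / % |
|---|---|---|
| 0.833 | 23.6 | 76.3 |
| 2.50 | 47.8 | 52.6 |
| 4.00 | 58.2 | 40.4 |
| 6.00 | 64.9 | 31.9 |
| 10.0 | 72.5 | 23.7 |
| 12.0 | 73.9 | 21.0 |

(each reading ± 0.5 percentage points)

- in percentages every species weighs as the substrate in it: one side product counts as two
- steps under discussion: substrate + partner <-> target; partner -> decomposed reagent; substrate + target -> side product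

* concentration of target at 30 h, in mM
* concentration of substrate at 30 h, in mM
* concentration of side product at 30 h, in mM

The gap in the balance stands in for it, since partner's decay takes no substrate with it. By 12.0 h target and substrate fall short of the charge by 5.10%, and that gap is the thing to watch on a repeat. The side step needs substrate and target together, so the gap should grow with the product of their fractions. Summing that product over time through the readings gives 2.33 h. Dividing gives s = 0.0219 h⁻¹, the side pace: the fraction of the charge entering the gap per hour, per unit of that product.

A second way uses the late readings. From 6.00 h the gap grows from 3.20% by 1.9 percentage points over a summed product of 1.08 h, which gives 0.0175 h⁻¹, lower than s. This second way cheats: a difference of two gaps scatters by 1 point on that gain, while the full gap scatters by 0.71 points on 5.10%. So we keep s. Holding the 12.0 h product to 30 h, and halving because one side product counts as two, we reckon c(side product) at 1.12 mM, on the high side since the product was still falling.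

The forecast gives c(target) 15.6 mM, c(substrate) 2.5 mM and c(side product) 1 mM, between 0.7 mM and 1.4 mM; of the side product it says: “it appears late, as expected for a step needing substrate and target together”. Our figure is higher than its value, inside its range.

The flask gives c(target) 14.9 mM, c(substrate) 3.13 mM, higher than forecast, and c(side product) 0.992 mM.

    substrate + partner ⇌ target (K = 1100 L mol⁻¹, k = 0.290 L mol⁻¹ min⁻¹)
    partner → decomposed reagent (k = 8.50 × 10⁻⁵ min⁻¹)
    substrate + target → side product (k = 0.00880 L mol⁻¹ min⁻¹)

Applied to the mean product between 15.0 h and 30.0 h, s gives this flask a side-product gain of 4.3 points, and the flask shows 4 points. The hour of the reading is the largest single effect on c(target) in this flask: read ten times later, it holds 7.56 mM, not 14.9 mM. The neighbour with 0.260 equiv of partner, on the same substrate charge, ends at 71.2% substrate and 19.5% target; s on that product over 30 h gives 9.12%, and that neighbour holds 9.25% side product.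

The numbers in the tables were computed for an exercise, noise included.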